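The numbers in the tables are calculated for substances that don't exist; the scatter is artificial.

If you have to pick one of these flasks within the hour, ask of each how much starting material is wasted for each part that becomes product.

all flasks: free enzyme 1.5 µM
- midnight: starting material 5.1 mM; protic impurity 3 mM; temperature 25 °C; run made earlier
- dawn: starting material 66 mM; protic impurity 3 mM; temperature 36 °C; run made earlier
- amber: starting material 50 mM; protic impurity 3.00 mM; temperature 30 °C; time 5.0 h
- green: starting material 10 mM; protic impurity 3.00 mM; temperature 30 °C; time 5.0 h
- violet: starting material 4.0 mM; protic impurity 3.00 mM; temperature 30 °C; time 5.0 h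
- ochre: starting material 25 mM; protic impurity 3.00 mM; temperature 30 °C; time 5.0 h
- red: starting material 5.0 mM; protic impurity 3.00 mM; temperature 30 °C; time 5.0 h
- grey: starting material 15 mM; protic impurity 3.00 mM; temperature 30 °C; time 5.0 h

- midnight (time / h: product / %, starting material / %): 0.200: 4.4, 76.2; 0.500: 7.2, 55.4; 1.00: 10.4, 37.3; 1.50: 14.1, 24.8; 2.00: 16.1, 17.3; 3.00: 19.7, 11.8; 4.00: 20.8, 5.5
- dawn (time / h: product / %, starting material / %): 0.250: 0.5, 9.6; 0.417: 1.9, 6.3; 0.667: 1.8, 3.8; 1.00: 2.8, 3.3; 1.50: 2.9, 0.3; 2.50: 4.3, 0.6; 4.00: 5.3, 0.3

(scatter of a reading: 1 percentage point)

- ranking by amount of product, in percent of the starting material charged, from high to low, at 5.0 h (amber / green / violet / ochre / red / grey)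
- the amount of product, in percent of the starting material charged of the flask you put first, at 5.0 h
- the amount of product, in percent of the starting material charged of the flask you put last, at 5.0 h

The dawn run lost 90.4% of its charge by 0.250 h, and the midnight run 23.8% by 0.200 h. The dawn run is richer but also warmer, so these readings do not part the two settings. A first-order path has a rate constant that takes the same fraction per hour at any concentration. A second-order loss takes a fraction that rises with concentration. If the loss is second-order, a richer flask at the same temperature should waste more of its charge.

Take the last midnight reading: 3.54. That is its waste odds, starting material lost otherwise per part that became product, the inverse of a selectivity factor. The same reading at dawn gives 17.8, a loose figure, since it divides by a product reading of 5.3% with a scatter of 1 percentage point.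

Now replace each falling curve by its mean, and take that mean as a fixed fraction of the charge. The odds, rival rate over product rate, then rise in a straight line with charge, by 0.234 /mM. The two runs stand at 25 °C and 36 °C, on either side of 30 °C, so I let this line serve for the asked flasks.

It gives violet 3.29 and amber 14.1, so amber's odds are higher than violet's. The product share is one over one plus the odds. That makes 23.3% for violet and 6.64% for amber, read as percent of the charge, which assumes little is left at 5.0 h.

The error of the mean is this. Under a second-order loss a rich charge falls faster. The dawn run, richer and warmer, had less left at 0.250 h, 9.6%, than the midnight run had at 0.200 h, 76.2%. Its mean is then a smaller fraction of its charge, and the line may flatter the flasks between the two runs. My order rests on the odds rising with charge, not on the height of the line.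

The forecast says violet > red > green > grey > ochre > amber, with 22% first and 5.5% last, on the ground that “Yield therefore falls as loading rises”. My order is the same, but my figures are higher than its figures at both ends.

The flasks give violet > red > green > grey > ochre > amber, with 23.8% first and 4.48% last.

    starting material + protic impurity → quenched substrate (k = 0.0290 /M/s, Ea = 48.0 kJ/mol)
    starting material + free enzyme ⇌ complex (K = 46.0 /M, k = 43000 /M/s, Ea = 24.0 kJ/mol, ΔH = −44.0 kJ/mol)
    complex → free enzyme + product (k = 1.10 /s, Ea = 71.0 kJ/mol)
    free enzyme → unfolded enzyme (k = 7.70 × 10⁻⁶ /s, Ea = 227 kJ/mol)
    2 starting material → homo dimer (k = 0.0420 /M/s, Ea = 58.0 kJ/mol)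
    (constants at 30 °C)

Amber's waste odds came to 21.2 at 5.00 h, with the 0.481% of starting material still left set aside, higher than the 14.1 of my line. In the equations the path to product runs through free enzyme, and the paths to homo dimer and quenched substrate do not. So raise free enzyme from 1.5 µM to 3.70 µM, amber otherwise unchanged, and divide the odds by that factor of 2.47. You get 8.60, a share of 10.4%. That neighbour flask gives 9.26%.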